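**Strategy**

The route rests on cutting two neighbouring bonds on ring A: O1–C8a of the lactone and C8–C1' of the side chain, with the C7 methoxy beside C8. A fluoride-generated C8–C8a aryne that carries a Z-acrylate on C4a is captured first by its own carboxylate, which closes pyranone ring B, and then, through the resulting C8 aryl anion, by an (S)-α-alkoxy aldehyde, which sets C1' by polar Felkin–Anh control. The precursor is a Z-cinnamic acid with ortho trimethylsilyl and triflate groups, used as its dry cesium salt in THF so that no proton donor competes. Four routine steps then exchange the 4-methoxybenzyl ether for the isovalerate.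

Key step: step 13

Remark (chemistry): the target is taken as 1'R,2'S (anti). (R)-9 maps onto (S)-16 without any exchange at the stereocentre, because the CIP ranks of its two carbon substituents swap. Aldehyde 16 is assumed to be configurationally labile (its C2–H is α to the carbonyl and allylic), so it is made last and used at once. Reagents without a compound number are treated as commercial.

**Route**

Step 1
Reactants: 1 2-bromoisovanillin (2-bromo-3-hydroxy-4-methoxybenzaldehyde)
Product: 2 2-bromo-3-(1,3-dioxolan-2-yl)-6-methoxyphenol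
Conditions: HOCH2CH2OH, pTsOH·H2O (cat.), PhMe, reflux, Dean–Stark
Reagents that add atoms: ethylene glycol, OCCO
Why: Acid-catalysed acetalisation with azeotropic removal of water masks the aldehyde as a 1,3-dioxolane that tolerates n-BuLi, while the phenol stays free for the next step.

Step 2
Reactants: 2 2-bromo-3-(1,3-dioxolan-2-yl)-6-methoxyphenol
Product: 5 3-(1,3-dioxolan-2-yl)-6-methoxy-2-(trimethylsilyl)phenyl trifluoromethanesulfonate, via aryl trimethylsilyl ether 3 (not isolated), via lithium 2-silylphenoxide 4 (not isolated)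
Conditions: HN(SiMe3)2, THF, reflux, then evaporate; n-BuLi, THF, −78 °C to rt; Tf2O, −78 °C
Reagents that add atoms: hexamethyldisilazane, C[Si](C)(C)N[Si](C)(C)C; trifluoromethanesulfonic anhydride, O=S(=O)(OS(=O)(=O)C(F)(F)F)C(F)(F)F
Why: O-silylation, bromine–lithium exchange at C2 and a 1,3 O→C silyl shift (retro-Brook rearrangement) give the lithium phenoxide that Tf2O caps, the standard one-flask entry to ortho-silylaryl triflates from ortho-bromophenols, and the dioxolane is inert throughout.

Step 3
Reactants: 5 3-(1,3-dioxolan-2-yl)-6-methoxy-2-(trimethylsilyl)phenyl trifluoromethanesulfonate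
Product: 6 3-formyl-6-methoxy-2-(trimethylsilyl)phenyl trifluoromethanesulfonate
Conditions: 1 M aq. HCl, THF, rt
Reagents that add atoms: water, O
Why: Dilute acid hydrolyses the dioxolane (acetal hydrolysis) far faster than it can protodesilylate an aryl silane whose ipso carbon is deactivated by the ortho triflate and not activated by the meta methoxy group.

Step 4
Reactants: 6 3-formyl-6-methoxy-2-(trimethylsilyl)phenyl trifluoromethanesulfonate
Product: 7 methyl (Z)-3-[4-methoxy-3-(trifluoromethylsulfonyloxy)-2-(trimethylsilyl)phenyl]acrylate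
Conditions: (CF3CH2O)2P(O)CH2CO2Me, KN(SiMe3)2, 18-crown-6, THF, −78 °C
Reagents that add atoms: methyl bis(2,2,2-trifluoroethyl)phosphonoacetate, COC(=O)CP(=O)(OCC(F)(F)F)OCC(F)(F)F
Why: In the Still–Gennari olefination the electron-poor phosphonate eliminates from the kinetic adduct before it can equilibrate, so the Z-enoate is expected, and the non-nucleophilic phosphonate anion leaves the silyl triflate alone.

Step 5
Reactants: 7 methyl (Z)-3-[4-methoxy-3-(trifluoromethylsulfonyloxy)-2-(trimethylsilyl)phenyl]acrylate
Product: 8 (Z)-3-[4-methoxy-3-(trifluoromethylsulfonyloxy)-2-(trimethylsilyl)phenyl]acrylic acid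
Conditions: Me3SnOH, 1,2-dichloroethane, 70 °C; then 5% aq. HCl wash
Reagents that add atoms: trimethyltin hydroxide, C[Sn](C)(C)O
Why: Me3SnOH transfers hydroxide to the ester carbonyl under neutral conditions (mild ester hydrolysis), which should spare the aryl triflate, the aryl silane and the Z-alkene that aqueous LiOH would put at risk.

Step 6
Reactants: 9 methyl (R)-2,2-dimethyl-1,3-dioxolane-4-carboxylate
Product: 10 (R)-N-methoxy-N,2,2-trimethyl-1,3-dioxolane-4-carboxamide
Conditions: MeNH(OMe)·HCl, iPrMgCl, THF, −20 °C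
Reagents that add atoms: N,O-dimethylhydroxylamine hydrochloride, CNOC.Cl
Why: The magnesium amide made from the hydroxylamine salt and iPrMgCl converts the ester into the Weinreb amide at low temperature (aminolysis), where the ring-locked α-stereocentre does not enolise.

Step 7
Reactants: 10 (R)-N-methoxy-N,2,2-trimethyl-1,3-dioxolane-4-carboxamide
Product: 11 1-[(R)-2,2-dimethyl-1,3-dioxolan-4-yl]ethanone
Conditions: MeMgBr, THF, 0 °C; aq. NH4Cl
Reagents that add atoms: methylmagnesium bromide, C[Mg]Br
Why: Grignard addition to a Weinreb amide stops at the chelated tetrahedral intermediate, so the methyl ketone is released only on work-up and is not over-added.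

Step 8
Reactants: 11 1-[(R)-2,2-dimethyl-1,3-dioxolan-4-yl]ethanone
Product: 12 (S)-2,2-dimethyl-4-(prop-1-en-2-yl)-1,3-dioxolane
Conditions: Ph3PCH3Br, KN(SiMe3)2, THF, −78 to 0 °C
Reagents that add atoms: methyltriphenylphosphonium bromide, C[P+](c1ccccc1)(c1ccccc1)c1ccccc1.[Br-]
Why: Wittig methylenation at low temperature should preserve the stereocentre, because the dioxolane holds the C4–H bond out of alignment with the carbonyl π system and so slows enolisation (the descriptor becomes S only through a change of CIP ranks).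

Step 9
Reactants: 12 (S)-2,2-dimethyl-4-(prop-1-en-2-yl)-1,3-dioxolane
Product: 13 (S)-3-methylbut-3-ene-1,2-diol
Conditions: Dowex 50WX8 (H+ form), MeOH/H2O (4:1), rt; filter
Reagents that add atoms: none
Why: Acidic resin hydrolyses the isopropylidene acetal (acetal hydrolysis) without ionising the allylic C–O bond, and filtration removes the acid so the water-soluble diol needs no extraction.

Step 10
Reactants: 13 (S)-3-methylbut-3-ene-1,2-diol
Product: 14 (4S)-2-(4-methoxyphenyl)-4-(prop-1-en-2-yl)-1,3-dioxolane (both C2 epimers)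
Conditions: 4-MeOC6H4CH(OMe)2, PPTS (cat.), CH2Cl2, rt
Reagents that add atoms: 4-methoxybenzaldehyde dimethyl acetal, COc1ccc(C(OC)OC)cc1
Why: Acid-catalysed transacetalisation gives the 4-methoxybenzylidene acetal of the 1,2-diol, whose acetal-carbon epimers converge in the next step.

Step 11
Reactants: 14 (4S)-2-(4-methoxyphenyl)-4-(prop-1-en-2-yl)-1,3-dioxolane
Product: 15 (S)-2-(4-methoxybenzyloxy)-3-methylbut-3-en-1-ol
Conditions: iBu2AlH, CH2Cl2, −78 to 0 °C; Rochelle salt work-up
Reagents that add atoms: none
Why: iBu2AlH coordinates the less hindered primary oxygen and cleaves that acetal C–O bond (reductive acetal opening), so the 4-methoxybenzyl group should stay on the secondary allylic oxygen and the primary alcohol is freed.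

Step 12
Reactants: 15 (S)-2-(4-methoxybenzyloxy)-3-methylbut-3-en-1-ol
Product: 16 (S)-2-(4-methoxybenzyloxy)-3-methylbut-3-enal
Conditions: Dess–Martin periodinane, NaHCO3, CH2Cl2, 0 °C to rt; short filtration, used at once
Reagents that add atoms: none
Why: Buffered Dess–Martin oxidation is fast and non-basic, which should avoid epimerisation at C2 and migration of the alkene into conjugation.

Step 13
Reactants: 8 (Z)-3-[4-methoxy-3-(trifluoromethylsulfonyloxy)-2-(trimethylsilyl)phenyl]acrylic acid; 16 (S)-2-(4-methoxybenzyloxy)-3-methylbut-3-enal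
Product: 20 8-[(1R,2S)-1-hydroxy-2-(4-methoxybenzyloxy)-3-methylbut-3-enyl]-7-methoxycoumarin, via cesium (Z)-acrylate salt 17 (not isolated), via aryne carboxylate 18 (not isolated), via 8-cesio-7-methoxycoumarin 19 (not isolated)
Conditions: Cs2CO3 (0.5 equiv), MeOH, 0 °C, then evaporate and dry (PhMe azeotrope, vacuum); 16 (2.5 equiv), CsF, 18-crown-6, 4 Å MS, THF, −20 °C to rt; AcOH quench
Reagents that add atoms: none
Why: Proposed new method: fluoride attacks silicon in the dry salt 17 and triflate leaves from C8, giving aryne 18 (C8≡C8a); the carboxylate oxygen, held next to C8a by the Z-alkene on C4a, adds there to form O1–C8a, and the C8 aryl anion 19, flanked by O1 and the C7 methoxy oxygen, then adds to the carbonyl of 16 to form C8–C1'. The closest known reaction types are O-arylation of carboxylates by arynes and three-component couplings of an aryne, a nucleophile and an aldehyde. Ring B closes in a 6-exo-dig mode, the attacked aryne bond lying outside the new six-membered lactone ring. C1' is set by polar Felkin–Anh addition, the C2–O bond of 16 standing anti to the incoming non-chelating cesium aryl, which should give the 1'R,2'S (anti) isomer. The step needs regioselectivity (oxygen to C8a, carbon to C8), secured both by the tether and by the bias of a 3-methoxyaryne toward attack meta to the methoxy group. It also needs the aryl anion to meet the aldehyde before a proton, which the bicarbonate-free preformed salt, THF in place of acetonitrile and excess aldehyde at low temperature are meant to secure.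

Step 14
Reactants: 20 8-[(1R,2S)-1-hydroxy-2-(4-methoxybenzyloxy)-3-methylbut-3-enyl]-7-methoxycoumarin
Product: 21 8-[(1R,2S)-1-(tert-butyldimethylsilyloxy)-2-(4-methoxybenzyloxy)-3-methylbut-3-enyl]-7-methoxycoumarin
Conditions: TBSOTf, 2,6-lutidine, CH2Cl2, −78 to 0 °C
Reagents that add atoms: tert-butyldimethylsilyl trifluoromethanesulfonate, CC(C)(C)[Si](C)(C)OS(=O)(=O)C(F)(F)F
Why: The silyl triflate with a hindered pyridine base silylates even the congested C1' benzylic alcohol (O-silylation) and leaves the lactone, the benzyl ether and the alkene untouched.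

Step 15
Reactants: 21 8-[(1R,2S)-1-(tert-butyldimethylsilyloxy)-2-(4-methoxybenzyloxy)-3-methylbut-3-enyl]-7-methoxycoumarin
Product: 22 8-[(1R,2S)-1-(tert-butyldimethylsilyloxy)-2-hydroxy-3-methylbut-3-enyl]-7-methoxycoumarin
Conditions: DDQ, CH2Cl2/pH 7 buffer (10:1), 0 °C to rt
Reagents that add atoms: none
Why: DDQ oxidises the electron-rich 4-methoxybenzyl ether to an oxocarbenium ion that water hydrolyses (oxidative debenzylation), while the silyl ether, the coumarin and the 1,1-disubstituted alkene are not oxidised under buffered conditions.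

Step 16
Reactants: 22 8-[(1R,2S)-1-(tert-butyldimethylsilyloxy)-2-hydroxy-3-methylbut-3-enyl]-7-methoxycoumarin; 23 isovaleryl chloride
Product: 24 (1R,2S)-1-(tert-butyldimethylsilyloxy)-1-(7-methoxy-2-oxo-2H-chromen-8-yl)-3-methylbut-3-en-2-yl 3-methylbutanoate
Conditions: pyridine, DMAP (cat.), CH2Cl2, 0 °C to rt
Reagents that add atoms: none
Why: DMAP-catalysed acylation of the free C2' alcohol by the acid chloride (nucleophilic catalysis) can only occur at C2' because O1' is silylated, and neither stereocentre is touched.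

Step 17
Reactants: 24 (1R,2S)-1-(tert-butyldimethylsilyloxy)-1-(7-methoxy-2-oxo-2H-chromen-8-yl)-3-methylbut-3-en-2-yl 3-methylbutanoate
Product: 25 (1R,2S)-1-hydroxy-1-(7-methoxy-2-oxo-2H-chromen-8-yl)-3-methylbut-3-en-2-yl 3-methylbutanoate (target)
Conditions: HF·pyridine, pyridine, THF, 0 °C to rt
Reagents that add atoms: none
Why: Buffered HF·pyridine cleaves the Si–O bond (desilylation) under weakly acidic conditions in which the isovalerate should not migrate from O2' to O1' as it could with basic fluoride, giving the target with both stereocentres intact.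

**Compound list**

1 | 2-bromoisovanillin (2-bromo-3-hydroxy-4-methoxybenzaldehyde) | COc1ccc(C=O)c(Br)c1O | starting material
2 | 2-bromo-3-(1,3-dioxolan-2-yl)-6-methoxyphenol | COc1ccc(C2OCCO2)c(Br)c1O | intermediate
3 | [2-bromo-3-(1,3-dioxolan-2-yl)-6-methoxyphenoxy]trimethylsilane | COc1ccc(C2OCCO2)c(Br)c1O[Si](C)(C)C | intermediate (not isolated)
4 | lithium 3-(1,3-dioxolan-2-yl)-6-methoxy-2-(trimethylsilyl)phenoxide | [Li+].COc1ccc(C2OCCO2)c([Si](C)(C)C)c1[O-] | intermediate (not isolated)
5 | 3-(1,3-dioxolan-2-yl)-6-methoxy-2-(trimethylsilyl)phenyl trifluoromethanesulfonate | COc1ccc(C2OCCO2)c([Si](C)(C)C)c1OS(=O)(=O)C(F)(F)F | intermediate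
6 | 3-formyl-6-methoxy-2-(trimethylsilyl)phenyl trifluoromethanesulfonate | COc1ccc(C=O)c([Si](C)(C)C)c1OS(=O)(=O)C(F)(F)F | intermediate
7 | methyl (Z)-3-[4-methoxy-3-(trifluoromethylsulfonyloxy)-2-(trimethylsilyl)phenyl]acrylate | COc1ccc(/C=C\C(=O)OC)c([Si](C)(C)C)c1OS(=O)(=O)C(F)(F)F | intermediate
8 | (Z)-3-[4-methoxy-3-(trifluoromethylsulfonyloxy)-2-(trimethylsilyl)phenyl]acrylic acid | COc1ccc(/C=C\C(=O)O)c([Si](C)(C)C)c1OS(=O)(=O)C(F)(F)F | intermediate
9 | methyl (R)-2,2-dimethyl-1,3-dioxolane-4-carboxylate | COC(=O)[C@H]1COC(C)(C)O1 | starting material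
10 | (R)-N-methoxy-N,2,2-trimethyl-1,3-dioxolane-4-carboxamide | CON(C)C(=O)[C@H]1COC(C)(C)O1 | intermediate
11 | 1-[(R)-2,2-dimethyl-1,3-dioxolan-4-yl]ethanone | CC(=O)[C@H]1COC(C)(C)O1 | intermediate
12 | (S)-2,2-dimethyl-4-(prop-1-en-2-yl)-1,3-dioxolane | C=C(C)[C@H]1COC(C)(C)O1 | intermediate
13 | (S)-3-methylbut-3-ene-1,2-diol | C=C(C)[C@H](O)CO | intermediate
14 | (4S)-2-(4-methoxyphenyl)-4-(prop-1-en-2-yl)-1,3-dioxolane (both C2 epimers) | C=C(C)[C@H]1COC(c2ccc(OC)cc2)O1 | intermediate
15 | (S)-2-(4-methoxybenzyloxy)-3-methylbut-3-en-1-ol | C=C(C)[C@H](OCc1ccc(OC)cc1)CO | intermediate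
16 | (S)-2-(4-methoxybenzyloxy)-3-methylbut-3-enal | C=C(C)[C@H](OCc1ccc(OC)cc1)C=O | intermediate
17 | cesium (Z)-3-[4-methoxy-3-(trifluoromethylsulfonyloxy)-2-(trimethylsilyl)phenyl]acrylate | [Cs+].COc1ccc(/C=C\C(=O)[O-])c([Si](C)(C)C)c1OS(=O)(=O)C(F)(F)F | intermediate (not isolated)
18 | cesium (Z)-3-(2,3-didehydro-4-methoxyphenyl)acrylate (aryne between C8 and C8a) | [Cs+].COC1=CC=C(/C=C\C(=O)[O-])C#C1 | intermediate (not isolated)
19 | 8-cesio-7-methoxycoumarin | [Cs]c1c(OC)ccc2ccc(=O)oc12 | intermediate (not isolated)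
20 | 8-[(1R,2S)-1-hydroxy-2-(4-methoxybenzyloxy)-3-methylbut-3-enyl]-7-methoxycoumarin | C=C(C)[C@H](OCc1ccc(OC)cc1)[C@H](O)c1c(OC)ccc2ccc(=O)oc12 | intermediate
21 | 8-[(1R,2S)-1-(tert-butyldimethylsilyloxy)-2-(4-methoxybenzyloxy)-3-methylbut-3-enyl]-7-methoxycoumarin | C=C(C)[C@H](OCc1ccc(OC)cc1)[C@H](O[Si](C)(C)C(C)(C)C)c1c(OC)ccc2ccc(=O)oc12 | intermediate
22 | 8-[(1R,2S)-1-(tert-butyldimethylsilyloxy)-2-hydroxy-3-methylbut-3-enyl]-7-methoxycoumarin | C=C(C)[C@H](O)[C@H](O[Si](C)(C)C(C)(C)C)c1c(OC)ccc2ccc(=O)oc12 | intermediate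
23 | isovaleryl chloride (3-methylbutanoyl chloride) | CC(C)CC(=O)Cl | starting material
24 | (1R,2S)-1-(tert-butyldimethylsilyloxy)-1-(7-methoxy-2-oxo-2H-chromen-8-yl)-3-methylbut-3-en-2-yl 3-methylbutanoate | C=C(C)[C@H](OC(=O)CC(C)C)[C@H](O[Si](C)(C)C(C)(C)C)c1c(OC)ccc2ccc(=O)oc12 | intermediate
25 | (1R,2S)-1-hydroxy-1-(7-methoxy-2-oxo-2H-chromen-8-yl)-3-methylbut-3-en-2-yl 3-methylbutanoate | C=C(C)[C@H](OC(=O)CC(C)C)[C@H](O)c1c(OC)ccc2ccc(=O)oc12 | target

**Step count and risks**

Total steps: 17. Longest linear sequence: 12 steps (9 to 25: steps 6–12, 13, 14–17).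

Step 13 (bears the new-method label). The aryl anion at C8 may be protonated before it reaches the aldehyde. Fluoride or the aryl anion may enolise 16, eroding configuration at C2 or moving the alkene into conjugation. Facial selectivity at C1' may be insufficient. The fallback uses known chemistry, sets out from 16 (with commercial 7-hydroxycoumarin as partner) and returns at 20. 7-Hydroxycoumarin is iodinated at C8 (I2, KI, aq. NH3) to 7-hydroxy-8-iodocoumarin F1 and O-methylated (MeI, K2CO3, acetone) to 8-iodo-7-methoxycoumarin F2. Nozaki–Hiyama–Kishi coupling of F2 with 16 (CrCl2, NiCl2 cat., DMF, rt) is neutral, tolerates the lactone and forms C8–C1' to give 20; the non-chelating organochromium reagent is expected to favour the same Felkin–Anh sense. Any 1'-epimer, 8-[(1S,2S)-1-hydroxy-2-(4-methoxybenzyloxy)-3-methylbut-3-enyl]-7-methoxycoumarin F3, would be recycled by Dess–Martin oxidation to the ketone 8-[(S)-2-(4-methoxybenzyloxy)-3-methylbut-3-enoyl]-7-methoxycoumarin F4. Chelation-controlled reduction of F4 with Zn(BH4)2 (Et2O, −20 °C) should then return the anti alcohol 20.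

Step 8. The basic ylide may enolise the α-alkoxy ketone and so lower the enantiomeric purity carried into 16, and the volatile alkene may be lost on concentration. The fallback runs from 11 back to 12 by Peterson olefination. Me3SiCH2MgCl premixed with anhydrous CeCl3 (THF, −78 °C) should add to 11 without enolisation to give the β-hydroxysilane 2-[(R)-2,2-dimethyl-1,3-dioxolan-4-yl]-1-(trimethylsilyl)propan-2-ol F5. KH (THF, 0 °C) then effects syn-elimination to 12, the alkene forming only toward the silylmethyl carbon.

Step 2. The O→C silyl shift may be incomplete at the crowded C2 position, the aryllithium may be protonated to the debrominated phenol, or acid traces in the Tf2O quench may damage the acetal. The fallback runs from 2 back to 5, makes the C–Si bond intermolecularly and separates the triflation. Two equivalents of n-BuLi (THF, −78 to 0 °C) deprotonate the phenol and exchange the bromine, and Me3SiCl silylates carbon and oxygen to give [3-(1,3-dioxolan-2-yl)-6-methoxy-2-(trimethylsilyl)phenoxy]trimethylsilane F6. K2CO3 in MeOH cleaves only the O–Si bond to give 3-(1,3-dioxolan-2-yl)-6-methoxy-2-(trimethylsilyl)phenol F7. F7 is isolated and triflated without acid using PhNTf2, Et3N and DMAP (CH2Cl2, rt) to give 5.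

**Further compounds**

F1 | step 13 | 7-hydroxy-8-iodocoumarin | Oc1ccc2ccc(=O)oc2c1I
F2 | step 13 | 8-iodo-7-methoxycoumarin | COc1ccc2ccc(=O)oc2c1I
F3 | step 13 | 8-[(1S,2S)-1-hydroxy-2-(4-methoxybenzyloxy)-3-methylbut-3-enyl]-7-methoxycoumarin | C=C(C)[C@H](OCc1ccc(OC)cc1)[C@@H](O)c1c(OC)ccc2ccc(=O)oc12
F4 | step 13 | 8-[(S)-2-(4-methoxybenzyloxy)-3-methylbut-3-enoyl]-7-methoxycoumarin | C=C(C)[C@H](OCc1ccc(OC)cc1)C(=O)c1c(OC)ccc2ccc(=O)oc12
F5 | step 8 | 2-[(R)-2,2-dimethyl-1,3-dioxolan-4-yl]-1-(trimethylsilyl)propan-2-ol (both carbinol epimers) | CC(O)(C[Si](C)(C)C)[C@H]1COC(C)(C)O1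
F6 | step 2 | [3-(1,3-dioxolan-2-yl)-6-methoxy-2-(trimethylsilyl)phenoxy]trimethylsilane | COc1ccc(C2OCCO2)c([Si](C)(C)C)c1O[Si](C)(C)C
F7 | step 2 | 3-(1,3-dioxolan-2-yl)-6-methoxy-2-(trimethylsilyl)phenol | COc1ccc(C2OCCO2)c([Si](C)(C)C)c1O
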